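**Plan**

- Retrosynthesis: after removal of two O-benzyl groups, each 2,2-dimethylpyran ring is cut at O1–C2, C3–C4 and C4–C4a (six bonds in all). This leaves 2',6'-di-O-benzylphloretin, two formaldehyde carbons and two molecules of 2-methylpropene.
- Enabling feature: in both pyran rings C4 is a CH2 on the arene, C3 a CH2 and C2 a gem-dimethyl carbon bound to a phenol oxygen. Each ring is thus one formaldehyde carbon plus the four carbons of 2-methylpropene laid across a phenol oxygen (O1) and its ortho carbon (C4a).
- Forward: the C6–C3–C6 chain is bought as naringenin. Its pyranone oxygen and its chelated 5-OH mask exactly the two ring A oxygens that must become benzyl ethers. MOM protection of the 7- and 4'-OH, alkaline ring-opening hydrogenation, double benzylation and MOM removal give the diphenol.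
- Both pyran rings then arise in one operation (boron-templated ortho-hydroxymethylation, then o-quinone methide/alkene [4+2] cycloaddition); hydrogenolysis of the benzyl ethers ends the route.
- Stereochemistry: the target is achiral and no stereocentre is created; the C2 centre of naringenin is erased in step 2.

Key step: step 5

Assumption: racemic naringenin is taken as the commercial starting material; either enantiomer would serve equally, since its only stereocentre is lost on ring opening.

**Step 1**
Reactants: 1 naringenin
Product: 2 5-hydroxy-7,4'-bis(methoxymethoxy)flavanone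
Conditions: MOMCl (2.2 equiv), i-Pr2NEt, CH2Cl2/DMF, 0 °C to rt
Reagents that add atoms: chloromethyl methyl ether, COCCl
Why: Phenol O-alkylation (Williamson-type acetal formation) is expected only at the 7- and 4'-hydroxyls, because the 5-hydroxyl is held in a hydrogen bond to the C4 carbonyl and the fourth ring A oxygen is locked in the pyranone ring.

**Step 2**
Reactants: 2 5-hydroxy-7,4'-bis(methoxymethoxy)flavanone
Product: 4 2',6'-dihydroxy-4,4'-bis(methoxymethoxy)dihydrochalcone, via ring-opened chalcone 3 (not isolated)
Conditions: H2 (1 atm), Pd/C, KOH (aq), EtOH, rt; then AcOH to pH 6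
Reagents that add atoms: none
Why: Hydroxide opens the 5-hydroxyflavanone by an E1cB retro-oxa-Michael reaction to the chalcone phenoxide, whose C=C bond is saturated by heterogeneous catalytic hydrogenation while the phenoxide-conjugated carbonyl and the base-stable MOM ethers stay untouched (the alkaline hydrogenation of flavanones to dihydrochalcones); the C2 stereocentre of 2 disappears here.

**Step 3**
Reactants: 4 2',6'-dihydroxy-4,4'-bis(methoxymethoxy)dihydrochalcone; 5 benzyl bromide
Product: 6 2',6'-bis(benzyloxy)-4,4'-bis(methoxymethoxy)dihydrochalcone
Conditions: BnBr (2.5 equiv), K2CO3, DMF, 60 °C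
Reagents that add atoms: benzyl bromide (5), BrCc1ccccc1
Why: Williamson ether synthesis: the only free hydroxyls are the two ortho to the ketone, the first is alkylated readily and the chelated second one on warming in DMF, while the MOM ethers and the ketone α-methylene are inert to carbonate.

**Step 4**
Reactants: 6 2',6'-bis(benzyloxy)-4,4'-bis(methoxymethoxy)dihydrochalcone
Product: 7 2',6'-di-O-benzylphloretin
Conditions: HCl (3 M aq), MeOH/THF, 50 °C
Reagents that add atoms: none
Why: Acid-catalysed acetal cleavage (transacetalisation to dimethoxymethane) frees the 4- and 4'-phenols, whereas aryl benzyl ethers and the ketone tolerate dilute HCl in methanol.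

**Step 5**
Reactants: 7 2',6'-di-O-benzylphloretin; 8 formaldehyde (as paraformaldehyde); 9 2-methylpropene
Product: 11 1-[5,7-bis(benzyloxy)-2,2-dimethylchroman-6-yl]-3-(2,2-dimethylchroman-6-yl)propan-1-one, via bis(benzodioxaborin) 10 (not isolated)
Conditions: PhB(OH)2 (2.4 equiv), (CH2O)n (2.4 equiv), EtCO2H (cat.), toluene, reflux (Dean–Stark); then 2-methylpropene (large excess), sealed autoclave, 180–200 °C
Reagents that add atoms: formaldehyde (8), C=O; 2-methylpropene (9), CC(C)=C; phenylboronic acid, OB(O)c1ccccc1 (its atoms stay only in intermediate 10)
Why: Each free phenol first forms an aryl phenylboronate that delivers formaldehyde to its own ortho carbon through a six-membered transition state (boron-templated electrophilic aromatic substitution) and holds the resulting o-hydroxybenzyl alcohol as a 2-phenyl-4H-1,3,2-benzodioxaborin, so the C4a–C4 bond of each future pyran is made once and only next to the free oxygen. At 180–200 °C each dioxaborin should extrude its phenylboron oxide unit (collected as the boroxine) in a retro-[4+2] fragmentation to give an o-quinone methide whose carbonyl oxygen is the former phenol oxygen, and this heterodiene is trapped by 2-methylpropene in an inverse-electron-demand hetero-Diels–Alder reaction. The closest known reaction type is the thermolysis of phenol–aldehyde–arylboronic acid adducts in the presence of 1,1-disubstituted alkenes to give 2,2-disubstituted chromans, here run at two independent sites of one molecule. Each pyran ring is closed by an intermolecular [4+2] cycloaddition in which C4–C3 and O1–C2 form in the same step, the alkene CH2 bonding to the electrophilic exocyclic methylene and the oxygen to the carbon that best carries positive charge, which fixes the 2,2-dimethyl pattern. No stereocentre is created because C2 bears two methyl groups. The selectivity needed is the choice of oxygen and ortho carbon on ring A: the benzyl ethers at O2' and O6' leave O4' as the only oxygen able to bind boron, its two ortho carbons are equivalent by the local symmetry of ring A (as are those of ring B), and an oxygen that has become a pyran ether cannot form a second quinone methide.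

**Step 6**
Reactants: 11 1-[5,7-bis(benzyloxy)-2,2-dimethylchroman-6-yl]-3-(2,2-dimethylchroman-6-yl)propan-1-one
Product: 12 1-(5,7-dihydroxy-2,2-dimethylchroman-6-yl)-3-(2,2-dimethylchroman-6-yl)propan-1-one (target)
Conditions: H2 (1 atm), Pd/C, EtOAc/EtOH, rt
Reagents that add atoms: none
Why: Catalytic hydrogenolysis of aryl benzyl ethers over Pd/C under 1 atm of H2 leaves the alkyl aryl ethers of both chromans and the hindered, electron-rich aryl ketone intact and gives the target.

**Compound list**

1 | naringenin, racemic (5,7-dihydroxy-2-(4-hydroxyphenyl)chroman-4-one) | O=C1CC(c2ccc(O)cc2)Oc2cc(O)cc(O)c12 | starting material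
2 | 5-hydroxy-7,4'-bis(methoxymethoxy)flavanone, racemic | COCOc1ccc(cc1)C1CC(=O)c2c(O)cc(OCOC)cc2O1 | intermediate
3 | (E)-2',6'-dihydroxy-4,4'-bis(methoxymethoxy)chalcone (present as its potassium phenoxide, not isolated) | COCOc1ccc(/C=C/C(=O)c2c(O)cc(OCOC)cc2O)cc1 | intermediate
4 | 2',6'-dihydroxy-4,4'-bis(methoxymethoxy)dihydrochalcone | COCOc1ccc(CCC(=O)c2c(O)cc(OCOC)cc2O)cc1 | intermediate
5 | benzyl bromide | BrCc1ccccc1 | starting material
6 | 2',6'-bis(benzyloxy)-4,4'-bis(methoxymethoxy)dihydrochalcone | COCOc1ccc(CCC(=O)c2c(OCc3ccccc3)cc(OCOC)cc2OCc2ccccc2)cc1 | intermediate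
7 | 2',6'-di-O-benzylphloretin | O=C(CCc1ccc(O)cc1)c1c(OCc2ccccc2)cc(O)cc1OCc1ccccc1 | intermediate
8 | formaldehyde (used as paraformaldehyde) | C=O | starting material
9 | 2-methylpropene | CC(C)=C | starting material
10 | 1-[5,7-bis(benzyloxy)-2-phenyl-4H-1,3,2-benzodioxaborin-6-yl]-3-(2-phenyl-4H-1,3,2-benzodioxaborin-6-yl)propan-1-one (not isolated) | O=C(CCc1ccc2OB(c3ccccc3)OCc2c1)c1c(OCc2ccccc2)cc2OB(c3ccccc3)OCc2c1OCc1ccccc1 | intermediate
11 | 1-[5,7-bis(benzyloxy)-2,2-dimethylchroman-6-yl]-3-(2,2-dimethylchroman-6-yl)propan-1-one | CC1(C)CCc2cc(CCC(=O)c3c(OCc5ccccc5)cc4c(c3OCc6ccccc6)CCC(C)(C)O4)ccc2O1 | intermediate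
12 | 1-(5,7-dihydroxy-2,2-dimethylchroman-6-yl)-3-(2,2-dimethylchroman-6-yl)propan-1-one (CNP0080574.0) | CC1(C)CCc2cc(CCC(=O)c3c(O)cc4c(c3O)CCC(C)(C)O4)ccc2O1 | target

Total step count: 6. Longest linear sequence: 6 steps (1 to 12).

**Steps most likely to fail**

Step 5. The two o-quinone methides are expected to be released at different temperatures (ring A earlier than ring B). Each may be lost to self-condensation or to addition of a still-free phenol before the volatile alkene intercepts it, so the second annulation may stay incomplete. Acid-promoted oligomerisation of 2-methylpropene and tert-butylation of the electron-rich ring A are further drains. The fallback sets out from 7 and builds the pyran carbons from a propargyl unit instead. Both phenols would be alkylated with 3-chloro-3-methylbut-1-yne (CuCl2·2H2O cat., DBU, MeCN, 0 °C) to give 2',6'-bis(benzyloxy)-4,4'-bis(2-methylbut-3-yn-2-yloxy)dihydrochalcone F1. Heating (N,N-diethylaniline, 180 °C) should trigger on each ring an aromatic Claisen rearrangement, a 1,5-hydrogen shift and a 6π electrocyclisation to give the bis(2,2-dimethyl-2H-chromene) F2. Hydrogenation of F2 (H2, Pd/C, EtOAc/EtOH) would saturate both chromene double bonds and cleave both benzyl ethers. This branch therefore comes back to the route at target 12 and replaces steps 5 and 6.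

Step 2. Ring opening may lag behind hydrogen uptake, so that flavanone is recovered or the aryl ketone is over-reduced, and MOM groups may be lost during acidification. The fallback sets out from 2 and postpones the reduction. Benzyl bromide 5 with K2CO3 in DMF at 60 °C should benzylate the chelated phenol, open the pyranone by E1cB elimination and benzylate the liberated phenoxide, giving (E)-2',6'-bis(benzyloxy)-4,4'-bis(methoxymethoxy)chalcone F3. Chemoselective hydrogenation of the enone C=C bond (H2, Pd/C poisoned with Ph2S, EtOAc, rt) would then give 6. The branch rejoins the route at 6 and replaces steps 2 and 3.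

Step 3. The second etherification may stall at the chelated phenoxide, and C-benzylation of the phloroglucinol ring may compete on prolonged heating. The fallback sets out from 4 and splits the operation. One equivalent of 5 with K2CO3 in acetone at rt should alkylate only the non-chelated phenol to give 6'-benzyloxy-2'-hydroxy-4,4'-bis(methoxymethoxy)dihydrochalcone F4. The remaining chelated phenol would then be etherified under Mitsunobu conditions (BnOH, PPh3, DIAD, THF), where no free phenoxide is present and ring C-alkylation is not expected. This returns to the route at 6.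

**Further compounds**

F1 | step 5 | 2',6'-bis(benzyloxy)-4,4'-bis(2-methylbut-3-yn-2-yloxy)dihydrochalcone | C#CC(C)(C)Oc1ccc(CCC(=O)c2c(OCc3ccccc3)cc(OC(C)(C)C#C)cc2OCc2ccccc2)cc1
F2 | step 5 | 1-[5,7-bis(benzyloxy)-2,2-dimethyl-2H-chromen-6-yl]-3-(2,2-dimethyl-2H-chromen-6-yl)propan-1-one | CC1(C)C=Cc2cc(CCC(=O)c3c(OCc5ccccc5)cc4c(c3OCc6ccccc6)C=CC(C)(C)O4)ccc2O1
F3 | step 2 | (E)-2',6'-bis(benzyloxy)-4,4'-bis(methoxymethoxy)chalcone | COCOc1ccc(/C=C/C(=O)c2c(OCc3ccccc3)cc(OCOC)cc2OCc2ccccc2)cc1
F4 | step 3 | 6'-benzyloxy-2'-hydroxy-4,4'-bis(methoxymethoxy)dihydrochalcone | COCOc1ccc(CCC(=O)c2c(O)cc(OCOC)cc2OCc2ccccc2)cc1
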